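Everything rests on cutting the isoflavan at C3–C1' and C4–C4a. C3 and C4 of ring C are read as the two carbons of a vinyl group that carries the quinone ring at one end and ring A at the other. An enantioselective palladium-catalysed conjunctive coupling makes both bonds and the C3 stereocentre in one operation. It leaves boron on C3, where C2 is then inserted. Its precursors are a pinacol arylboronate whose triisopropylsilyl-protected phenol masks the quinone, halide-free vinyllithium, and a ring A triflate with a benzyl ether on the future O1. Homologation, oxidation, O1–C2 closure and phenol oxidation finish the route.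

Key step: step 8

Assumption: the ligand is (Rp,R'p)-1,1'-bis[bis(4-methoxy-3,5-dimethylphenyl)phosphino]-2,2'-bis[(S)-α-(dimethylamino)benzyl]ferrocene, called (Rp,Rp)-MandyPhos below. It is taken, by analogy with simple aryl cases, to lead to the (S)-configured coupling product. Both antipodes are commercial, so the other one would be used if a test coupling shows the opposite sense.

Step 1
Reactants: 1 2,3-dimethoxyphenol
Product: 2 (2,3-dimethoxyphenoxy)triisopropylsilane
Conditions: TIPSCl, imidazole, DMF, rt
Reagents that add atoms: triisopropylsilyl chloride, CC(C)[Si](Cl)(C(C)C)C(C)C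
Why: Imidazole-promoted O-silylation of a phenol is routine, and the bulky triisopropylsilyl ether is chosen because it withstands organolithium reagents and mild aqueous base later on and helps to block C6 in the borylation.

Step 2
Reactants: 2 (2,3-dimethoxyphenoxy)triisopropylsilane; 3 bis(pinacolato)diboron
Product: 4 2-[3,4-dimethoxy-5-(triisopropylsilyloxy)phenyl]-4,4,5,5-tetramethyl-1,3,2-dioxaborolane
Conditions: [Ir(OMe)(cod)]2 (1.5 mol %), dtbpy (3 mol %), THF, 80 °C
Reagents that add atoms: none
Why: Iridium-catalysed aromatic C–H borylation (Miyaura–Hartwig type) is governed by sterics, and in this 1,2,3-trisubstituted benzene only C5–H has no ortho substituent, so boron should enter there.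

Step 3
Reactants: 5 2,3,4-trimethoxyphenol
Product: 6 2-hydroxy-3,4,5-trimethoxybenzaldehyde
Conditions: (CH2O)n, MgCl2, Et3N, MeCN, reflux; aq. HCl work-up
Reagents that add atoms: paraformaldehyde (as formaldehyde), C=O
Why: The magnesium-mediated ortho-formylation of phenols (Casnati–Skattebøl reaction) delivers formaldehyde within a magnesium phenoxide chelate and therefore only to an ortho carbon, of which C6 is the sole free one, a second formaldehyde then oxidising the benzylic alkoxide by hydride transfer.

Step 4
Reactants: 6 2-hydroxy-3,4,5-trimethoxybenzaldehyde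
Product: 7 2-(benzyloxy)-3,4,5-trimethoxybenzaldehyde
Conditions: BnBr, K2CO3, DMF, 50 °C
Reagents that add atoms: benzyl bromide, BrCc1ccccc1
Why: Williamson etherification with a reactive benzylic halide is reliable, and benzyl is preferred to a silyl group because it cannot wander between the two neighbouring oxygens once the second phenol is unveiled.

Step 5
Reactants: 7 2-(benzyloxy)-3,4,5-trimethoxybenzaldehyde
Product: 9 2-(benzyloxy)-3,4,5-trimethoxyphenol, via aryl formate 8 (not isolated)
Conditions: mCPBA, CH2Cl2, 0 °C to rt; aq. NaHCO3 wash; then K2CO3 (0.2 equiv), MeOH, rt, N2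
Reagents that add atoms: 3-chloroperoxybenzoic acid, OOC(=O)c1cccc(Cl)c1
Why: Since the aldehyde no longer bears a free ortho or para hydroxy group, the alkaline Dakin protocol is replaced by a Baeyer–Villiger oxidation, in which the electron-rich aryl group migrates to oxygen, and the formate is removed by mild methanolysis.

Step 6
Reactants: 9 2-(benzyloxy)-3,4,5-trimethoxyphenol
Product: 10 2-(benzyloxy)-3,4,5-trimethoxyphenyl trifluoromethanesulfonate
Conditions: Tf2O, pyridine, CH2Cl2, 0 °C
Reagents that add atoms: trifluoromethanesulfonic anhydride, O=S(=O)(OS(=O)(=O)C(F)(F)F)C(F)(F)F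
Why: O-Sulfonylation of a phenol with triflic anhydride and pyridine is the standard way to an aryl triflate and touches none of the ethers.

Step 7
Reactants: 11 iodoethene (vinyl iodide)
Product: 12 vinyllithium (halide-free, titrated THF solution)
Conditions: n-BuLi, pentane, −78 °C; solid filtered under Ar, washed with pentane, dissolved in THF
Reagents that add atoms: n-butyllithium, [Li]CCCC
Why: Iodine–lithium exchange gives butyl iodide and no lithium halide, and because vinyllithium is insoluble in cold pentane it can be washed free of the alkyl iodide, which matters because halide would occupy the vacant site of the cationic palladium species in step 8.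

Step 8
Reactants: 4 2-[3,4-dimethoxy-5-(triisopropylsilyloxy)phenyl]-4,4,5,5-tetramethyl-1,3,2-dioxaborolane; 12 vinyllithium; 10 2-(benzyloxy)-3,4,5-trimethoxyphenyl trifluoromethanesulfonate
Product: 14 (S)-2-{2-[2-(benzyloxy)-3,4,5-trimethoxyphenyl]-1-[3,4-dimethoxy-5-(triisopropylsilyloxy)phenyl]ethyl}-4,4,5,5-tetramethyl-1,3,2-dioxaborolane, via lithium vinylborate complex 13 (not isolated)
Conditions: 4 + 12, THF, 0 °C to rt; then 10, Pd(OAc)2 (3 mol %), (Rp,Rp)-MandyPhos (3.6 mol %), THF, 60 °C
Reagents that add atoms: none
Why: Triflate 10 adds oxidatively to zerovalent palladium, and since triflate does not remain bound the arylpalladium cation (divalent palladium) can take up the vinyl π bond of 13; this coordination triggers migration of the aryl group from boron to the internal carbon, anti to the metal (C3–C1'), while palladium becomes σ-bonded to the terminal carbon, and reductive elimination then joins that carbon to ring A (C4–C4a). The closest known reaction type is the enantioselective palladium-catalysed conjunctive cross-coupling of vinylboron ate complexes with aryl triflates, applied here to two more highly oxygenated arenes. No ring is closed in this step. The only new stereocentre, C3, is controlled by the chiral bisphosphine, which selects the face of the vinyl group that palladium binds and thereby the opposite face on which the aryl group arrives, so that (S)-14 is expected. The step needs the metallate shift to be faster than direct Suzuki–Miyaura transfer of aryl or vinyl from boron and than β-hydride elimination of the alkylpalladium intermediate, which is secured by the weakly coordinating triflate and the absence of lithium halide (palladium stays cationic), by the sluggish transmetallation of a pinacol ate complex and by the wide bite angle of the ligand, which favours reductive elimination. The migrating ring has two free ortho positions and is electron-rich, both of which help the shift, whereas the ortho-benzyloxy group of 10 is the main steric burden and the reason why the risk of the route is placed here.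

Step 9
Reactants: 14 (S)-2-{2-[2-(benzyloxy)-3,4,5-trimethoxyphenyl]-1-[3,4-dimethoxy-5-(triisopropylsilyloxy)phenyl]ethyl}-4,4,5,5-tetramethyl-1,3,2-dioxaborolane
Product: 17 (S)-3-[2-(benzyloxy)-3,4,5-trimethoxyphenyl]-2-[3,4-dimethoxy-5-(triisopropylsilyloxy)phenyl]propan-1-ol, via chloromethylborate complex 15 (not isolated), via homologated pinacolboronate 16 (not isolated)
Conditions: BrCH2Cl, n-BuLi, THF, −78 °C to rt; then NaBO3·4H2O, THF/H2O, rt
Reagents that add atoms: bromochloromethane, ClCBr; sodium perborate tetrahydrate, [Na+].[O-]OB=O.O.O.O.O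
Why: In this Matteson homologation chloromethyllithium generated in the presence of 14 adds to boron and the benzylic carbon migrates with retention while chloride leaves, so C3 keeps its configuration and gains C2, and the perborate oxidation of the primary C–B bond is mild enough to spare the aryl silyl ether that hot alkaline peroxide could attack.

Step 10
Reactants: 17 (S)-3-[2-(benzyloxy)-3,4,5-trimethoxyphenyl]-2-[3,4-dimethoxy-5-(triisopropylsilyloxy)phenyl]propan-1-ol
Product: 18 6-{(2S)-3-hydroxy-2-[3,4-dimethoxy-5-(triisopropylsilyloxy)phenyl]propyl}-2,3,4-trimethoxyphenol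
Conditions: H2 (1 atm), 10 % Pd/C, EtOAc, rt
Reagents that add atoms: none
Why: Catalytic hydrogenolysis cleaves only the benzyl aryl ether, since the silyl ether, the methyl ethers and the all-carbon C3 centre offer no hydrogenolysable bond.

Step 11
Reactants: 18 6-{(2S)-3-hydroxy-2-[3,4-dimethoxy-5-(triisopropylsilyloxy)phenyl]propyl}-2,3,4-trimethoxyphenol
Product: 19 (S)-3-[3,4-dimethoxy-5-(triisopropylsilyloxy)phenyl]-6,7,8-trimethoxychroman
Conditions: PPh3, DIAD, THF (0.02 M), 0 °C to rt
Reagents that add atoms: none
Why: The intramolecular Mitsunobu etherification closes ring C by a 6-exo-tet displacement at the activated primary carbon C2 by the only free phenol (O1), a closure familiar from isoflavan chemistry that does not involve C3.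

Step 12
Reactants: 19 (S)-3-[3,4-dimethoxy-5-(triisopropylsilyloxy)phenyl]-6,7,8-trimethoxychroman
Product: 20 (S)-2,3-dimethoxy-5-(6,7,8-trimethoxychroman-3-yl)phenol
Conditions: Bu4NF, AcOH, THF, 0 °C
Reagents that add atoms: none
Why: Fluoride-induced desilylation is driven by the strong Si–F bond, and the acetic acid buffer protonates the electron-rich phenoxide at once and so guards it against aerial oxidation.

Step 13
Reactants: 20 (S)-2,3-dimethoxy-5-(6,7,8-trimethoxychroman-3-yl)phenol
Product: 21 abruquinone B, (S)-2,3-dimethoxy-5-(6,7,8-trimethoxychroman-3-yl)cyclohexa-2,5-diene-1,4-dione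
Conditions: (KSO3)2NO (2.5 equiv), KH2PO4 buffer, acetone/H2O, rt
Reagents that add atoms: potassium nitrosodisulfonate, [K+].[K+].[O]N(S(=O)(=O)[O-])S(=O)(=O)[O-]
Why: In the Teuber oxidation one nitroxyl radical removes the phenolic hydrogen, a second couples through oxygen at the free para carbon C2' and loss of imidodisulfonate gives the p-quinone, a conversion well known for 2,3-dimethoxy-5-alkylphenols, while the fully etherified ring A (which cerium-based oxidants would endanger) is left alone and the near-neutral buffer avoids enolisation at C3.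

Compound list
1 | 2,3-dimethoxyphenol | COc1cccc(O)c1OC | starting material
2 | (2,3-dimethoxyphenoxy)triisopropylsilane | COc1cccc(O[Si](C(C)C)(C(C)C)C(C)C)c1OC | intermediate
3 | bis(pinacolato)diboron | CC1(C)OB(OC1(C)C)B1OC(C)(C)C(C)(C)O1 | starting material
4 | 2-[3,4-dimethoxy-5-(triisopropylsilyloxy)phenyl]-4,4,5,5-tetramethyl-1,3,2-dioxaborolane | COc1cc(B2OC(C)(C)C(C)(C)O2)cc(O[Si](C(C)C)(C(C)C)C(C)C)c1OC | intermediate
5 | 2,3,4-trimethoxyphenol | COc1ccc(O)c(OC)c1OC | starting material
6 | 2-hydroxy-3,4,5-trimethoxybenzaldehyde | COc1cc(C=O)c(O)c(OC)c1OC | intermediate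
7 | 2-(benzyloxy)-3,4,5-trimethoxybenzaldehyde | COc1cc(C=O)c(OCc2ccccc2)c(OC)c1OC | intermediate
8 | 2-(benzyloxy)-3,4,5-trimethoxyphenyl formate | COc1cc(OC=O)c(OCc2ccccc2)c(OC)c1OC | intermediate
9 | 2-(benzyloxy)-3,4,5-trimethoxyphenol | COc1cc(O)c(OCc2ccccc2)c(OC)c1OC | intermediate
10 | 2-(benzyloxy)-3,4,5-trimethoxyphenyl trifluoromethanesulfonate | COc1cc(OS(=O)(=O)C(F)(F)F)c(OCc2ccccc2)c(OC)c1OC | intermediate
11 | iodoethene (vinyl iodide) | C=CI | starting material
12 | vinyllithium | [Li]C=C | intermediate
13 | lithium [3,4-dimethoxy-5-(triisopropylsilyloxy)phenyl](ethenyl)(pinacolato)borate | [Li+].C=C[B-]1(OC(C)(C)C(C)(C)O1)c1cc(OC)c(OC)c(O[Si](C(C)C)(C(C)C)C(C)C)c1 | intermediate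
14 | (S)-2-{2-[2-(benzyloxy)-3,4,5-trimethoxyphenyl]-1-[3,4-dimethoxy-5-(triisopropylsilyloxy)phenyl]ethyl}-4,4,5,5-tetramethyl-1,3,2-dioxaborolane | CC1(C)OB(OC1(C)C)[C@@H](Cc1cc(OC)c(OC)c(OC)c1OCc1ccccc1)c1cc(OC)c(OC)c(O[Si](C(C)C)(C(C)C)C(C)C)c1 | intermediate
15 | lithium (chloromethyl){(S)-2-[2-(benzyloxy)-3,4,5-trimethoxyphenyl]-1-[3,4-dimethoxy-5-(triisopropylsilyloxy)phenyl]ethyl}(pinacolato)borate | [Li+].ClC[B-]1(OC(C)(C)C(C)(C)O1)[C@@H](Cc1cc(OC)c(OC)c(OC)c1OCc1ccccc1)c1cc(OC)c(OC)c(O[Si](C(C)C)(C(C)C)C(C)C)c1 | intermediate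
16 | (S)-2-{3-[2-(benzyloxy)-3,4,5-trimethoxyphenyl]-2-[3,4-dimethoxy-5-(triisopropylsilyloxy)phenyl]propyl}-4,4,5,5-tetramethyl-1,3,2-dioxaborolane | CC1(C)OB(OC1(C)C)C[C@@H](Cc1cc(OC)c(OC)c(OC)c1OCc1ccccc1)c1cc(OC)c(OC)c(O[Si](C(C)C)(C(C)C)C(C)C)c1 | intermediate
17 | (S)-3-[2-(benzyloxy)-3,4,5-trimethoxyphenyl]-2-[3,4-dimethoxy-5-(triisopropylsilyloxy)phenyl]propan-1-ol | OC[C@@H](Cc1cc(OC)c(OC)c(OC)c1OCc1ccccc1)c1cc(OC)c(OC)c(O[Si](C(C)C)(C(C)C)C(C)C)c1 | intermediate
18 | 6-{(2S)-3-hydroxy-2-[3,4-dimethoxy-5-(triisopropylsilyloxy)phenyl]propyl}-2,3,4-trimethoxyphenol | OC[C@@H](Cc1cc(OC)c(OC)c(OC)c1O)c1cc(OC)c(OC)c(O[Si](C(C)C)(C(C)C)C(C)C)c1 | intermediate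
19 | (S)-3-[3,4-dimethoxy-5-(triisopropylsilyloxy)phenyl]-6,7,8-trimethoxychroman | COc1cc([C@H]2COc3c(cc(OC)c(OC)c3OC)C2)cc(O[Si](C(C)C)(C(C)C)C(C)C)c1OC | intermediate
20 | (S)-2,3-dimethoxy-5-(6,7,8-trimethoxychroman-3-yl)phenol | COc1cc([C@H]2COc3c(cc(OC)c(OC)c3OC)C2)cc(O)c1OC | intermediate
21 | abruquinone B, (S)-2,3-dimethoxy-5-(6,7,8-trimethoxychroman-3-yl)cyclohexa-2,5-diene-1,4-dione | COC1=C(OC)C(=O)C([C@H]2COc3c(cc(OC)c(OC)c3OC)C2)=CC1=O | target

Total step count: 13.
Longest linear sequence: 10 steps (5 → 6 → 7 → 9 → 10 → 14 → 17 → 18 → 19 → 20 → 21).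

Steps most likely to fail

1. Step 8. The electron-rich, ortho-substituted triflate may add slowly to palladium and crowd the alkene-binding site. Direct aryl or vinyl transfer from boron, protodeboronation or poor facial selectivity could then take over. The fallback sets out from 4 and comes back at 14, and it makes the stereocentre and the two C–C bonds in separate operations. Suzuki–Miyaura vinylation of 4 with vinyl bromide (Pd(PPh3)4, K3PO4, THF/H2O) would give the styrene (5-ethenyl-2,3-dimethoxyphenoxy)triisopropylsilane F1. Enantioselective syn-diboration of its alkene with 3 (Pt(dba)3, TADDOL-derived phosphonite of the appropriate antipode) would give (S)-2,2'-{1-[3,4-dimethoxy-5-(triisopropylsilyloxy)phenyl]ethane-1,2-diyl}bis(4,4,5,5-tetramethyl-1,3,2-dioxaborolane) F2. The less hindered primary C–B bond would then be coupled selectively with 10 (Pd(OAc)2, RuPhos, K3PO4, THF/H2O) to give 14.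

2. Step 9. The short-lived carbenoid may be captured incompletely by the hindered secondary boronate, a second insertion may occur, or the aryl silyl ether may be lost during the oxidation. The fallback sets out from 14 and comes back at 17, and it brings in C2 as part of a vinyl group instead of a carbenoid. Zweifel olefination of 14 with 12 (then iodine and NaOMe) should give, with retention at C3, (R)-{5-[1-(2-(benzyloxy)-3,4,5-trimethoxyphenyl)but-3-en-2-yl]-2,3-dimethoxyphenoxy}triisopropylsilane F3. Oxidative cleavage of the terminal alkene (OsO4 cat., NaIO4, 2,6-lutidine, dioxane/H2O) would give (S)-3-[2-(benzyloxy)-3,4,5-trimethoxyphenyl]-2-[3,4-dimethoxy-5-(triisopropylsilyloxy)phenyl]propanal F4. This aldehyde is reduced at once in the same flask with NaBH4 to 17, so that it has little time to enolise.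

3. Step 13. The radical oxidant may attack the ortho carbon C6'. The lipophilic phenol may also react sluggishly in the aqueous medium, and forcing the reaction could degrade ring A. The fallback sets out from 20 and comes back at 21, and it fixes the regiochemistry by an ionic C–N bond formation before any oxidation. Para-nitrosation with the small nitrosonium electrophile (NaNO2, aq. HCl/EtOH, 0 °C) would give (S)-2,3-dimethoxy-4-nitroso-5-(6,7,8-trimethoxychroman-3-yl)phenol F5, the tautomer of the quinone monooxime. Reduction with Na2S2O4 would give (S)-4-amino-2,3-dimethoxy-5-(6,7,8-trimethoxychroman-3-yl)phenol F6. Brief oxidation with aqueous FeCl3/HCl at 0 °C, with hydrolysis of the quinone imine, would give 21.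

Further compounds
F1 | step 8 | (5-ethenyl-2,3-dimethoxyphenoxy)triisopropylsilane | C=Cc1cc(OC)c(OC)c(O[Si](C(C)C)(C(C)C)C(C)C)c1
F2 | step 8 | (S)-2,2'-{1-[3,4-dimethoxy-5-(triisopropylsilyloxy)phenyl]ethane-1,2-diyl}bis(4,4,5,5-tetramethyl-1,3,2-dioxaborolane) | CC1(C)OB(OC1(C)C)[C@@H](CB1OC(C)(C)C(C)(C)O1)c1cc(OC)c(OC)c(O[Si](C(C)C)(C(C)C)C(C)C)c1
F3 | step 9 | (R)-{5-[1-(2-(benzyloxy)-3,4,5-trimethoxyphenyl)but-3-en-2-yl]-2,3-dimethoxyphenoxy}triisopropylsilane | C=C[C@@H](Cc1cc(OC)c(OC)c(OC)c1OCc1ccccc1)c1cc(OC)c(OC)c(O[Si](C(C)C)(C(C)C)C(C)C)c1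
F4 | step 9 | (S)-3-[2-(benzyloxy)-3,4,5-trimethoxyphenyl]-2-[3,4-dimethoxy-5-(triisopropylsilyloxy)phenyl]propanal | O=C[C@@H](Cc1cc(OC)c(OC)c(OC)c1OCc1ccccc1)c1cc(OC)c(OC)c(O[Si](C(C)C)(C(C)C)C(C)C)c1
F5 | step 13 | (S)-2,3-dimethoxy-4-nitroso-5-(6,7,8-trimethoxychroman-3-yl)phenol | COc1c(N=O)c([C@H]2COc3c(cc(OC)c(OC)c3OC)C2)cc(O)c1OC
F6 | step 13 | (S)-4-amino-2,3-dimethoxy-5-(6,7,8-trimethoxychroman-3-yl)phenol | COc1c(N)c([C@H]2COc3c(cc(OC)c(OC)c3OC)C2)cc(O)c1OC
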